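I started from what is left over at the end, the unbound protic impurity, and asked what that leftover says about the ring.

    starting material → ring (k1 = 0.21 s⁻¹)
    starting material + starting material ⇌ open dimer (K2 = 88 L mol⁻¹, k2 = 73 L mol⁻¹ s⁻¹)
    starting material + protic impurity → quenched substrate (k3 = 46 L mol⁻¹ s⁻¹)
    ring → over-reaction product (k4 = 5.9 × 10⁻⁶ s⁻¹)
    solid substrate ⇌ starting material, rate k5*(cs5 - [starting material]) while solid is left; crystals form when [starting material] > cs5 (cs5 = 7.2 mM, k5 = 0.028 s⁻¹)

| flask | solid substrate | protic impurity | time |
|---|---|---|---|
| maple | 20 mM | 0.120 mM | 5.0 min |
| larch | 20 mM | 0.300 mM | 5.0 min |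
| ash | 20 mM | 1.00 mM | 5.0 min |
| elm | 20 mM | 3.00 mM | 5.0 min |
| birch | 20 mM | 10.0 mM | 5.0 min |

- amount of ring at the end, in percent of the solid substrate charged for maple, larch, ash, elm, birch, in this order
- how the row runs (rises all the way / falls all the way / falls, then rises / hardly changes / rises, then falls)

- a species is counted by the solid substrate in it: one open dimer counts as two
- where a step has two of a species, its rate is k times that concentration squared, and two are used at each turn
- given per volume of solution although it is solid: solid substrate
- at the start none of the solid substrate is in solution
- "hardly changes" means that all values lie within two and a half points (for a concentration: within two and a half percent of the largest)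
- run time (maple): 5.0 min

First I checked that the charge is through by the end. Dissolving at its fastest needs 1.65 min, the half-life of starting material by ring closure is 0.055 min, and the open dimer returns with a half-life of 0.836 s. These are shorter than 5.0 min, so I took the end of each run to hold ring, quenched substrate and a little over-reaction product.

Ring forms at 0.21 s⁻¹ times [starting material], and protic impurity dies at 46 L mol⁻¹ s⁻¹ times [starting material] times [protic impurity], so one clock serves both: the time integral of [starting material]. However the solid and the open dimer shape that integral, a ring share r of the charge means the impurity has seen the exponent rX. Here X is the quench ceiling, the exponent for a whole charge passing through ring, 46 L mol⁻¹ s⁻¹ times 20 mM over 0.21 s⁻¹, which is 4.38. The impurity left is then e^(−rX), and what it consumed comes off the ring.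

A larger r consumes more impurity and returns a smaller r, so the passes land on alternate sides. Ring has a half-life of 33 h, far beyond 5.0 min, so it can lose at most 0.177% of itself, and I took that off the floors. The first pass gave floors of 99.2%, 98.3%, 94.9% and 85.0% for maple, larch, ash and elm. The second pass gave ceilings of 99.4%, 98.5%, 95.1% and 85.4%. Birch swung wider, with ring made at 50.6%, 55.4%, 54.4% and 54.6%, so its floor after the allowance was 54.3%.

The forecast, 99.3%, 98.38%, 94.94%, 85.24% and 54.5%, falls all the way, held that “By 5 min all substrate has reacted, leaving only ring and quenched substrate.”, and for birch my floor stood at 54.3% and my last ceiling at 54.6%. The flasks gave 99.3%, 98.4%, 94.9%, 85.2% and 54.5%, which falls all the way.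

Birch loses ring because starting material passes to quenched substrate: with that step taken away, birch goes from 54.5% to 99.9%. The depletion of protic impurity holds back part of that loss: with [protic impurity] held at its charge, birch gives 31.3%. That is the selectivity factor of 0.21 s⁻¹ against 46 L mol⁻¹ s⁻¹ times 10.0 mM, a ring share of 31.3%. In birch the impurity does not stay: a ring share of 54.5% on the ceiling 4.38 leaves 9.19% of its charge, and the flask holds 9.2%. In elm, 85.2% on the same ceiling leaves 2.40%, and the flask holds 2.4%.

(The numbers were set for the occasion; what happens was integrated by code.)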